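**Plan**
- Retrosynthesis: after the three MOM ethers are removed, ring C is cut at C2–C3 and at C4–C4a in one formal [4+2] disconnection. This gives a ring A aryloxymethyl pivalate and a ring B dioxolanone silyl ketene acetal that carries C3–C4.
- Enabling feature: the O1–C2 aryl ether sits on a phloroglucinol ring A whose two free ortho CH positions are strongly nucleophilic and equivalent by symmetry. Ionised at C2 it is a cationic 2-oxadiene (C2=O1–C8a=C4a), and the C3–C4 α-hydroxy-acid unit can be carried as a ketene acetal at the acyl oxidation level.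
- Forward order: ring A fragment from phloroglucinol (steps 1–5), ring B fragment from 4-bromo-3-methoxyphenol (steps 6–12), union with closure of ring C (step 13), MOM removal (step 14).
- Stereochemistry: C3 derives from an (S)-mandelate made by asymmetric transfer hydrogenation. Its configuration is stored in the tert-butyl acetal centre of a cis-dioxolanone (a temporary ring, self-regeneration of stereocentres), which directs C2–C3 bond formation to the opposite face and leaves as pivalaldehyde in the same step.

Key step: step 13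

Remark: chroman-4-one numbering (O1, C2, C3, C4, C4a–C8a) is used and the SMILES fixes C3 as (R); prenyl = 3-methylbut-2-en-1-yl, MOM = methoxymethyl, ArB = 2-methoxy-4-(methoxymethoxy)-3-prenylphenyl.

Step 1
Reactants: 1 phloroglucinol
Product: 2 3,5-bis(methoxymethoxy)phenol
Conditions: MeOCH2Cl (2.0 equiv), i-Pr2NEt, DMF, 0 °C → rt
Reagents that add atoms: chloromethyl methyl ether, COCCl
Why: Williamson-type etherification of the phenoxide; the symmetric triol reacts statistically, so the bis-ether is separated from the mono- and tris-ethers, which can be recycled.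

Step 2
Reactants: 2 3,5-bis(methoxymethoxy)phenol
Product: 3 [3,5-bis(methoxymethoxy)phenoxy]triisopropylsilane
Conditions: i-Pr3SiCl, imidazole, DMF, rt
Reagents that add atoms: chlorotriisopropylsilane, CC(C)[Si](Cl)(C(C)C)C(C)C
Why: Standard silylation of the remaining phenol; the bulky, non-coordinating silyl ether leaves the carbon between the two MOM ethers as the only doubly activated site for metalation.

Step 3
Reactants: 3 [3,5-bis(methoxymethoxy)phenoxy]triisopropylsilane
Product: 5 [3,5-bis(methoxymethoxy)-4-prenylphenoxy]triisopropylsilane, via aryllithium 4 (not isolated)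
Conditions: n-BuLi, THF, 0 °C; then CuBr·SMe2 (10 mol %), prenyl bromide, −78 °C → rt
Reagents that add atoms: prenyl bromide, CC(C)=CCBr
Why: Directed ortho-metalation: n-BuLi is chelated by both MOM oxygens and deprotonates the carbon between them, and the aryllithium is alkylated at the primary carbon of prenyl bromide, copper catalysis favouring the linear SN2 product.

Step 4
Reactants: 5 [3,5-bis(methoxymethoxy)-4-prenylphenoxy]triisopropylsilane
Product: 6 3,5-bis(methoxymethoxy)-4-prenylphenol
Conditions: n-Bu4NF, THF, 0 °C
Reagents that add atoms: none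
Why: Fluoride-induced cleavage of the aryl silyl ether (Si–F bond formation) should free the phenol without touching the MOM ethers or the alkene.

Step 5
Reactants: 6 3,5-bis(methoxymethoxy)-4-prenylphenol
Product: 7 [3,5-bis(methoxymethoxy)-4-prenylphenoxy]methyl pivalate
Conditions: ClCH2OC(O)t-Bu, K2CO3, NaI (cat.), DMF, rt
Reagents that add atoms: chloromethyl pivalate, CC(C)(C)C(=O)OCCl
Why: Williamson etherification of the phenoxide with the chloromethyl ester under iodide catalysis should give the acyloxymethyl ether, the hindered pivaloyl carbonyl resisting acyl transfer.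

Step 6
Reactants: 8 4-bromo-3-methoxyphenol
Product: 9 1-bromo-2-methoxy-4-(methoxymethoxy)benzene
Conditions: MeOCH2Cl, i-Pr2NEt, CH2Cl2, 0 °C → rt
Reagents that add atoms: chloromethyl methyl ether, COCCl
Why: Williamson-type MOM protection of the phenol, which also turns this oxygen into a strong directing group for the next step.

Step 7
Reactants: 9 1-bromo-2-methoxy-4-(methoxymethoxy)benzene
Product: 11 1-bromo-2-methoxy-4-(methoxymethoxy)-3-prenylbenzene, via aryllithium 10 (not isolated)
Conditions: LiN(i-Pr)2, THF, −78 °C; then CuBr·SMe2 (10 mol %), prenyl bromide, −78 → 0 °C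
Reagents that add atoms: prenyl bromide, CC(C)=CCBr
Why: Directed ortho-metalation with a lithium amide (no halogen–lithium exchange) removes the most acidic proton, between the methoxy and MOM-oxy groups and meta to bromine so that no aryne can form, and the aryllithium is alkylated as in step 3.

Step 8
Reactants: 11 1-bromo-2-methoxy-4-(methoxymethoxy)-3-prenylbenzene
Product: 13 ethyl 2-ArB-2-oxoacetate, via aryllithium 12 (not isolated)
Conditions: n-BuLi, THF, −78 °C; then inverse addition to (CO2Et)2 (3 equiv), THF, −78 °C
Reagents that add atoms: diethyl oxalate, CCOC(=O)C(=O)OCC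
Why: Bromine–lithium exchange followed by acylation of the aryllithium with excess oxalate should stop at the α-keto ester, because the tetrahedral adduct persists at −78 °C until the quench.

Step 9
Reactants: 13 ethyl 2-ArB-2-oxoacetate
Product: 14 ethyl (2S)-2-hydroxy-2-ArB-acetate
Conditions: RuCl[(R,R)-TsDPEN](p-cymene) (1 mol %), HCO2H/Et3N (5:2), DMF, 25 °C
Reagents that add atoms: none
Why: Noyori-type asymmetric transfer hydrogenation: the ruthenium hydride adds to the ketone face fixed by the CH/π contact between the arene ligand and the aryl group, which with the (R,R)-ligand should give the (S)-hydroxy ester (same facial sense as the reduction of benzil), the trisubstituted alkene being inert.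

Step 10
Reactants: 14 ethyl (2S)-2-hydroxy-2-ArB-acetate
Product: 15 (2S)-2-hydroxy-2-ArB-acetic acid
Conditions: LiOH, THF/H2O, 0 °C → rt; then 1 M HCl to pH 3, 0 °C
Reagents that add atoms: lithium hydroxide, [Li+].[OH-]
Why: Saponification of the ester; the carbinol centre should not epimerise under these mild conditions and the MOM ethers should survive the brief cold acidification.

Step 11
Reactants: 15 (2S)-2-hydroxy-2-ArB-acetic acid
Product: 17 (2S,5S)-2-tert-butyl-5-ArB-1,3-dioxolan-4-one (cis), via bis-silyl derivative 16 (not isolated)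
Conditions: (Me3Si)2NH, Me3SiCl (cat.), CH2Cl2, rt, evaporate; then t-BuCHO, Me3SiOTf (5 mol %), CH2Cl2, −78 °C
Reagents that add atoms: pivalaldehyde, CC(C)(C)C=O
Why: Silyl-transfer acetalisation without Brønsted acid (Noyori-type conditions): the bis-silyl derivative condenses with pivalaldehyde under kinetic control to give the cis-dioxolanone, so the new acetal centre (tert-butyl cis to the aryl group) stores the configuration of C5, the first stage of self-regeneration of stereocentres; any trans isomer must be removed because it would lead to the wrong enantiomer.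

Step 12
Reactants: 17 (2S,5S)-2-tert-butyl-5-ArB-1,3-dioxolan-4-one
Product: 19 {[(2S)-2-tert-butyl-5-ArB-1,3-dioxol-4-yl]oxy}trimethylsilane, via lithium enolate 18 (not isolated)
Conditions: LiN(i-Pr)2, THF, −78 °C; then Me3SiCl, −78 → 0 °C; pentane, filtration under argon; used crude
Reagents that add atoms: chlorotrimethylsilane, C[Si](C)(C)Cl
Why: Deprotonation to the planar lithium enolate erases the C5 centre but not the acetal centre, and O-silylation of the ester enolate with Me3SiCl gives the silyl ketene acetal.

Step 13
Reactants: 7 [3,5-bis(methoxymethoxy)-4-prenylphenoxy]methyl pivalate; 19 {[(2S)-2-tert-butyl-5-ArB-1,3-dioxol-4-yl]oxy}trimethylsilane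
Product: 21 (3R)-3-hydroxy-3-ArB-5,7-bis(methoxymethoxy)-6-prenylchroman-4-one, via silyl ketal 20 (not isolated)
Conditions: 7 (1.0 equiv), 19 (1.3 equiv), 2,6-di-tert-butyl-4-methylpyridine (1.5 equiv), 4 Å MS, CH2Cl2, −78 °C; Me3SiOTf (1.2 equiv) added last, −78 → −20 °C; then H2O/THF, citric acid (cat.), 0 °C
Reagents that add atoms: none
Why: Proposed new method: Me3SiOTf ionises the pivaloyloxymethyl acetal of 7 to the O-aryl oxocarbenium ion (cationic 2-oxadiene C2=O1–C8a=C4a), the ketene-acetal carbon of 19 attacks C2 (Mukaiyama-type alkoxymethylation, C2–C3), and the resulting O-silyl carboxonium ion at C4 acylates the adjacent ortho carbon of the phloroglucinol ring (Friedel–Crafts, C4–C4a), the pyridine base taking up the proton; the silyl ketal 20 then collapses on aqueous work-up to the ketone and the free 3-OH with loss of pivalaldehyde. The closest known reaction type is the oxa-Povarov formal [4+2] annulation of aryl oxocarbenium ions with alkenes to chromans, extended here to a ketene acetal so that C4 arrives at the ketone oxidation level; both halves (alkoxymethylation of silyl ketene acetals by acyloxy acetals, acylation of phloroglucinol ethers by activated carboxyl derivatives) are known separately. Ring C closes in a 6-exo-trig mode at the carboxonium carbon, with the arene π bond inside the new ring, and the temporary dioxolane stays cis-fused until work-up. C3 is the only new stereocentre that is kept: the electrophile adds to the planar dioxole on the face opposite the tert-butyl group of the (2S)-acetal carbon, which should give (R). The step needs C- over O-alkylation (normal for silyl ketene acetals), ionisation of the acyloxy acetal in preference to the three MOM acetals (carboxylate is by far the better leaving group towards a silyl triflate at low temperature, and MOM cleavage by this reagent needs bipyridyl and higher temperature as in step 14), and arene capture of the acyl cation (six-membered transition state onto a trioxygenated ring; silyl loss to triflate only regenerates the promoter, which can re-form the cation). Regiochemistry is not an issue because the two ortho positions of 7 are equivalent by symmetry.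

Step 14
Reactants: 21 (3R)-3-hydroxy-3-ArB-5,7-bis(methoxymethoxy)-6-prenylchroman-4-one
Product: 23 (3R)-3,5,7-trihydroxy-3-(4-hydroxy-2-methoxy-3-prenylphenyl)-6-prenylchroman-4-one (target), via tetrakis-silyl ether 22 (not isolated)
Conditions: Me3SiOTf (8 equiv), 2,2'-bipyridyl (12 equiv), CH2Cl2, 0 °C → rt; then H2O/MeOH, rt
Reagents that add atoms: none
Why: Aprotic MOM cleavage: the silyl triflate–bipyridyl pair converts each aryl MOM ether into the aryl silyl ether (the methoxymethyl group passes to bipyridyl) and water then hydrolyses the silyl ethers; no Brønsted acid is present, which should spare the tertiary benzylic carbinol and the prenyl groups, and C3 is not involved.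

**Compound list**
1 | phloroglucinol (benzene-1,3,5-triol) | Oc1cc(O)cc(O)c1 | starting material
2 | 3,5-bis(methoxymethoxy)phenol | COCOc1cc(O)cc(OCOC)c1 | intermediate
3 | [3,5-bis(methoxymethoxy)phenoxy]triisopropylsilane | COCOc1cc(O[Si](C(C)C)(C(C)C)C(C)C)cc(OCOC)c1 | intermediate
4 | [2,6-bis(methoxymethoxy)-4-(triisopropylsilyloxy)phenyl]lithium | COCOc1cc(O[Si](C(C)C)(C(C)C)C(C)C)cc(OCOC)c1[Li] | intermediate (not isolated)
5 | [3,5-bis(methoxymethoxy)-4-prenylphenoxy]triisopropylsilane | COCOc1cc(O[Si](C(C)C)(C(C)C)C(C)C)cc(OCOC)c1CC=C(C)C | intermediate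
6 | 3,5-bis(methoxymethoxy)-4-prenylphenol | COCOc1cc(O)cc(OCOC)c1CC=C(C)C | intermediate
7 | [3,5-bis(methoxymethoxy)-4-prenylphenoxy]methyl pivalate | COCOc1cc(OCOC(=O)C(C)(C)C)cc(OCOC)c1CC=C(C)C | intermediate
8 | 4-bromo-3-methoxyphenol | COc1cc(O)ccc1Br | starting material
9 | 1-bromo-2-methoxy-4-(methoxymethoxy)benzene | COCOc1ccc(Br)c(OC)c1 | intermediate
10 | [3-bromo-2-methoxy-6-(methoxymethoxy)phenyl]lithium | COCOc1ccc(Br)c(OC)c1[Li] | intermediate (not isolated)
11 | 1-bromo-2-methoxy-4-(methoxymethoxy)-3-prenylbenzene | COCOc1ccc(Br)c(OC)c1CC=C(C)C | intermediate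
12 | [2-methoxy-4-(methoxymethoxy)-3-prenylphenyl]lithium | COCOc1ccc([Li])c(OC)c1CC=C(C)C | intermediate (not isolated)
13 | ethyl 2-[2-methoxy-4-(methoxymethoxy)-3-prenylphenyl]-2-oxoacetate | CCOC(=O)C(=O)c1ccc(OCOC)c(CC=C(C)C)c1OC | intermediate
14 | ethyl (2S)-2-hydroxy-2-[2-methoxy-4-(methoxymethoxy)-3-prenylphenyl]acetate | CCOC(=O)[C@@H](O)c1ccc(OCOC)c(CC=C(C)C)c1OC | intermediate
15 | (2S)-2-hydroxy-2-[2-methoxy-4-(methoxymethoxy)-3-prenylphenyl]acetic acid | OC(=O)[C@@H](O)c1ccc(OCOC)c(CC=C(C)C)c1OC | intermediate
16 | trimethylsilyl (2S)-2-ArB-2-(trimethylsilyloxy)acetate | C[Si](C)(C)OC(=O)[C@@H](O[Si](C)(C)C)c1ccc(OCOC)c(CC=C(C)C)c1OC | intermediate (not isolated)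
17 | (2S,5S)-2-tert-butyl-5-[2-methoxy-4-(methoxymethoxy)-3-prenylphenyl]-1,3-dioxolan-4-one (tert-butyl and aryl cis) | O=C1O[C@@H](C(C)(C)C)O[C@H]1c2ccc(OCOC)c(CC=C(C)C)c2OC | intermediate
18 | lithium (2S)-2-tert-butyl-5-ArB-1,3-dioxol-4-olate | [Li]OC1=C(c2ccc(OCOC)c(CC=C(C)C)c2OC)O[C@H](C(C)(C)C)O1 | intermediate (not isolated)
19 | {[(2S)-2-tert-butyl-5-ArB-1,3-dioxol-4-yl]oxy}trimethylsilane | C[Si](C)(C)OC1=C(c2ccc(OCOC)c(CC=C(C)C)c2OC)O[C@H](C(C)(C)C)O1 | intermediate
20 | (2S,3aR,9bR)-2-tert-butyl-3a-ArB-7,9-bis(methoxymethoxy)-8-prenyl-9b-(trimethylsilyloxy)-3a,4-dihydro-9bH-[1,3]dioxolo[4,5-c]chromene (cis-fused silyl ketal across C3–C4 of the chroman; tert-butyl and ArB on the same face) | C[Si](C)(C)O[C@@]12O[C@@H](C(C)(C)C)O[C@]1(c3ccc(OCOC)c(CC=C(C)C)c3OC)COc4cc(OCOC)c(CC=C(C)C)c(OCOC)c42 | intermediate (not isolated)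
21 | (3R)-3-hydroxy-3-[2-methoxy-4-(methoxymethoxy)-3-prenylphenyl]-5,7-bis(methoxymethoxy)-6-prenylchroman-4-one | COc1c([C@@]2(O)COc3cc(OCOC)c(CC=C(C)C)c(OCOC)c3C2=O)ccc(OCOC)c1CC=C(C)C | intermediate
22 | (3R)-3-[2-methoxy-3-prenyl-4-(trimethylsilyloxy)phenyl]-6-prenyl-3,5,7-tris(trimethylsilyloxy)chroman-4-one | COc1c([C@@]2(O[Si](C)(C)C)COc3cc(O[Si](C)(C)C)c(CC=C(C)C)c(O[Si](C)(C)C)c3C2=O)ccc(O[Si](C)(C)C)c1CC=C(C)C | intermediate (not isolated)
23 | (3R)-3,5,7-trihydroxy-3-[4-hydroxy-2-methoxy-3-prenylphenyl]-6-prenylchroman-4-one | COc1c([C@@]2(O)COc3cc(O)c(CC=C(C)C)c(O)c3C2=O)ccc(O)c1CC=C(C)C | target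

**Step count**
Total steps: 14. Longest linear sequence: 9 steps (8 → 23, steps 6–14); the ring A branch (1 → 7) is 5 steps and joins at step 13.

**Steps most likely to fail**

Step 13 (proposed new method). The cascade may stop after the first bond: the O-silyl carboxonium ion can lose its silyl group and the neutral lactone may then not acylate the arene, or the MOM acetals may ionise in competition. The fallback uses known reactions and sets out from 7 and 19. The same partners are combined with catalytic Me3SiOTf (10 mol %, CH2Cl2, −78 °C, no base), a conventional Mukaiyama-type alkoxymethylation that should stop at the alkylated dioxolanone (2S,5R)-2-tert-butyl-5-{[3,5-bis(methoxymethoxy)-4-prenylphenoxy]methyl}-5-ArB-1,3-dioxolan-4-one F1, with the same facial control. LiOH in THF/H2O opens the acetal lactone, with loss of pivalaldehyde, to (2R)-3-[3,5-bis(methoxymethoxy)-4-prenylphenoxy]-2-hydroxy-2-ArB-propanoic acid F2. Trifluoroacetic anhydride in CH2Cl2 at 0 °C forms the mixed anhydride (and the trifluoroacetate of the carbinol) and closes ring C by intramolecular Friedel–Crafts acylation to the 3-O-trifluoroacetate of 21 F3. NaHCO3 in methanol removes the trifluoroacetyl group and the route is rejoined at 21.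

Step 14. The silyl triflate may ionise the tertiary benzylic C3–O bond, with elimination towards the isoflavone, before all three MOM groups are exchanged. The fallback sets out from 21 and masks the carbinol first. Ac2O, DMAP and Et3N in CH2Cl2 should give (3R)-3-acetoxy-3-ArB-5,7-bis(methoxymethoxy)-6-prenylchroman-4-one F4, in which the acyl group lowers the basicity of the C3 oxygen. Dilute HCl in MeOH/THF at room temperature then cleaves the MOM ethers to (3R)-3-acetoxy-5,7-dihydroxy-3-(4-hydroxy-2-methoxy-3-prenylphenyl)-6-prenylchroman-4-one F5. K2CO3 in degassed methanol at 0 °C removes the activated α-keto acetate and the route arrives at 23.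

Step 9. Facial discrimination may be poor for this ortho-methoxy aryl glyoxylate, and any loss of enantiopurity is carried through to C3. The fallback sets out from 13 and replaces catalytic control by resolution. NaBH4 in ethanol at 0 °C gives racemic ethyl 2-hydroxy-2-ArB-acetate F6, and LiOH in THF/H2O gives racemic 2-hydroxy-2-ArB-acetic acid F7. Crystallisation with 1-phenylethylamine (the enantiomer whose salt with the required acid is the less soluble one) gives the 1-phenylethylammonium salt of the (S)-acid F8. Cold acidification liberates the acid and the route is rejoined at 15; cis-dioxolanone 17 can be recrystallised to raise the enantiopurity further.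

**Further compounds**
F1 | step 13 | (2S,5R)-2-tert-butyl-5-{[3,5-bis(methoxymethoxy)-4-prenylphenoxy]methyl}-5-[2-methoxy-4-(methoxymethoxy)-3-prenylphenyl]-1,3-dioxolan-4-one | O=C1O[C@@H](C(C)(C)C)O[C@]1(c2ccc(OCOC)c(CC=C(C)C)c2OC)COc3cc(OCOC)c(CC=C(C)C)c(OCOC)c3
F2 | step 13 | (2R)-3-[3,5-bis(methoxymethoxy)-4-prenylphenoxy]-2-hydroxy-2-[2-methoxy-4-(methoxymethoxy)-3-prenylphenyl]propanoic acid | OC(=O)[C@@](O)(c1ccc(OCOC)c(CC=C(C)C)c1OC)COc1cc(OCOC)c(CC=C(C)C)c(OCOC)c1
F3 | step 13 | (3R)-3-[2-methoxy-4-(methoxymethoxy)-3-prenylphenyl]-5,7-bis(methoxymethoxy)-4-oxo-6-prenylchroman-3-yl trifluoroacetate | COc1c([C@@]2(OC(=O)C(F)(F)F)COc3cc(OCOC)c(CC=C(C)C)c(OCOC)c3C2=O)ccc(OCOC)c1CC=C(C)C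
F4 | step 14 | (3R)-3-[2-methoxy-4-(methoxymethoxy)-3-prenylphenyl]-5,7-bis(methoxymethoxy)-4-oxo-6-prenylchroman-3-yl acetate | COc1c([C@@]2(OC(C)=O)COc3cc(OCOC)c(CC=C(C)C)c(OCOC)c3C2=O)ccc(OCOC)c1CC=C(C)C
F5 | step 14 | (3R)-5,7-dihydroxy-3-(4-hydroxy-2-methoxy-3-prenylphenyl)-4-oxo-6-prenylchroman-3-yl acetate | COc1c([C@@]2(OC(C)=O)COc3cc(O)c(CC=C(C)C)c(O)c3C2=O)ccc(O)c1CC=C(C)C
F6 | step 9 | racemic ethyl 2-hydroxy-2-[2-methoxy-4-(methoxymethoxy)-3-prenylphenyl]acetate | CCOC(=O)C(O)c1ccc(OCOC)c(CC=C(C)C)c1OC
F7 | step 9 | racemic 2-hydroxy-2-[2-methoxy-4-(methoxymethoxy)-3-prenylphenyl]acetic acid | OC(=O)C(O)c1ccc(OCOC)c(CC=C(C)C)c1OC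
F8 | step 9 | 1-phenylethylammonium (2S)-2-hydroxy-2-[2-methoxy-4-(methoxymethoxy)-3-prenylphenyl]acetate (one enantiomer of the amine; the SMILES omits its configuration) | [O-]C(=O)[C@@H](O)c1ccc(OCOC)c(CC=C(C)C)c1OC.CC([NH3+])c1ccccc1
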